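**Strategy.** Rhodisin is cut at C3–C4 of the pyran ring of the lower, C8-linked epigallocatechin unit. Because C4 sits on C4a of the lower A ring and C3 on the O1-bound C2, this bond can be made as a C3=C4 alkene by ring-closing metathesis between a vinyl group on C4a and the vinyl group of a branched O1-allyl ether that already holds C2 in the right configuration. One operation closes the lower heterocycle as a 2-aryl-2H-chromene; hydroboration, oxidation and hydride reduction then set the cis 3-ol. The precursor is the benzyl-protected upper epigallocatechin gallate whose C4 carries a 2-vinylaryl 1-arylallyl ether.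

Key step: step 12

Remarks on the chemistry:
- The carbon that becomes lower C2 is (S) by the sequence rules in the metathesis precursor and in the 2H-chromene, because aryl outranks the vinylic carbon. The same spatial arrangement is 2R once C3 bears oxygen, as in the target.
- The upper O3 carries the tri-O-benzylgalloyl ester of the target from step 7 on, not a temporary protecting group. No deprotection and no acylation of the crowded upper 3-hydroxyl are then needed after the dimer is built, and the ester also directs the C4 arylation.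
- 3,4,5-Trihydroxybenzaldehyde, (−)-epigallocatechin, 3,4,5-tris(benzyloxy)benzoic acid and 3,5-bis(benzyloxy)phenol are taken as purchased.
- The configuration of every compound is the one written in its SMILES; "4β" means trans to O3 and to the C2 aryl group of the upper unit.

**Route**

Step 1
Reactants: 1 3,4,5-trihydroxybenzaldehyde
Product: 2 3,4,5-tris(benzyloxy)benzaldehyde
Conditions: BnBr (3.3 equiv), K2CO3, DMF, rt to 60 °C
Reagents that add atoms: benzyl bromide, BrCc1ccccc1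
Why: Williamson etherification of the three phenols, with the aldehyde inert to carbonate base.

Step 2
Reactants: 2 3,4,5-tris(benzyloxy)benzaldehyde
Product: 3 ethyl (E)-3-[3,4,5-tris(benzyloxy)phenyl]prop-2-enoate
Conditions: (EtO)2P(O)CH2CO2Et, NaH, THF, 0 °C to rt
Reagents that add atoms: triethyl phosphonoacetate, CCOC(=O)CP(=O)(OCC)OCC
Why: Horner–Wadsworth–Emmons olefination, which is reliably E-selective with aromatic aldehydes.

Step 3
Reactants: 3 ethyl (E)-3-[3,4,5-tris(benzyloxy)phenyl]prop-2-enoate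
Product: 4 (E)-3-[3,4,5-tris(benzyloxy)phenyl]prop-2-en-1-ol
Conditions: DIBAL-H (2.2 equiv), CH2Cl2, −78 to 0 °C; Rochelle salt work-up
Reagents that add atoms: none
Why: 1,2-reduction of the enoate by DIBAL-H, which leaves the alkene geometry and the benzyl ethers untouched.

Step 4
Reactants: 4 (E)-3-[3,4,5-tris(benzyloxy)phenyl]prop-2-en-1-ol
Product: 5 tert-butyl (E)-3-[3,4,5-tris(benzyloxy)phenyl]allyl carbonate
Conditions: Boc2O, Bu4NHSO4 (cat.), 30% aq NaOH, CH2Cl2, 0 °C to rt
Reagents that add atoms: di-tert-butyl dicarbonate, CC(C)(C)OC(=O)OC(=O)OC(C)(C)C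
Why: phase-transfer O-acylation of the primary allylic alcohol; the tert-butyl carbonate is chosen so that step 11 releases only hindered tert-butoxide, which cannot transesterify the gallate.

Step 5
Reactants: 6 (−)-epigallocatechin
Product: 7 5,7,3',4',5'-penta-O-benzyl-(−)-epigallocatechin
Conditions: BnBr (5.5 equiv), K2CO3, DMF, 0 °C to rt, argon
Reagents that add atoms: benzyl bromide, BrCc1ccccc1
Why: Williamson etherification that is selective for the five phenols over the secondary 3-hydroxyl under carbonate base, with air excluded to protect the pyrogallol ring.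

Step 6
Reactants: 7 5,7,3',4',5'-penta-O-benzyl-(−)-epigallocatechin
Product: 8 4β-(2-ethoxyethoxy)-5,7,3',4',5'-penta-O-benzylepigallocatechin
Conditions: DDQ (2 equiv), 2-ethoxyethanol (5 equiv), CH2Cl2, rt
Reagents that add atoms: 2-ethoxyethanol, CCOCCO
Why: DDQ benzylic oxidation, in which hydride abstraction from C4 gives a quinone-methide-type cation that the alcohol traps on the face opposite the cis C2-aryl and C3-hydroxyl groups (3,4-trans), as is established for benzylated flavan-3-ols.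

Step 7
Reactants: 8 4β-(2-ethoxyethoxy)-5,7,3',4',5'-penta-O-benzylepigallocatechin; 9 3,4,5-tris(benzyloxy)benzoic acid
Product: 10 4β-(2-ethoxyethoxy)-5,7,3',4',5'-penta-O-benzylepigallocatechin 3-O-[3,4,5-tris(benzyloxy)benzoate]
Conditions: DCC, DMAP, CH2Cl2, rt
Reagents that add atoms: none
Why: Steglich esterification of the only free hydroxyl under neutral conditions that do not ionise the C4 ether.

Step 8
Reactants: 10 4β-(2-ethoxyethoxy)-5,7,3',4',5'-penta-O-benzylepigallocatechin 3-O-[3,4,5-tris(benzyloxy)benzoate]; 11 3,5-bis(benzyloxy)phenol (4 equiv)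
Product: 12 4β-[4,6-bis(benzyloxy)-2-hydroxyphenyl]-5,7,3',4',5'-penta-O-benzylepigallocatechin 3-O-[3,4,5-tris(benzyloxy)benzoate]
Conditions: BF3·OEt2 (0.5 equiv), CH2Cl2, −78 to −30 °C; Et3N quench
Reagents that add atoms: none
Why: Friedel–Crafts alkylation in which the C4 cation is shielded on the O3 face by the neighbouring gallate carbonyl and the C2 aryl, so the phenol enters trans (4β) through the ring carbon ortho to its hydroxyl, which is less crowded than the carbon between the two benzyloxy groups, in line with the C8-over-C6 preference of benzylated flavan nucleophiles.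

Step 9
Reactants: 12 4β-[4,6-bis(benzyloxy)-2-hydroxyphenyl]-5,7,3',4',5'-penta-O-benzylepigallocatechin 3-O-[3,4,5-tris(benzyloxy)benzoate]
Product: 14 4β-[4,6-bis(benzyloxy)-3-formyl-2-hydroxyphenyl]-5,7,3',4',5'-penta-O-benzylepigallocatechin 3-O-[3,4,5-tris(benzyloxy)benzoate], via salicyl alcohol 13 (not isolated)
Conditions: MgCl2 (3 equiv), Et3N (6 equiv), (CH2O)n (8 equiv), THF, 65 °C
Reagents that add atoms: paraformaldehyde (as formaldehyde), C=O
Why: Casnati–Skattebøl ortho-formylation, in which the magnesium phenoxide delivers formaldehyde to the only free ortho carbon and a second formaldehyde oxidises the resulting salicyl alcohol by hydride transfer, so the para carbon and the fully etherified rings are not attacked.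

Step 10
Reactants: 14 4β-[4,6-bis(benzyloxy)-3-formyl-2-hydroxyphenyl]-5,7,3',4',5'-penta-O-benzylepigallocatechin 3-O-[3,4,5-tris(benzyloxy)benzoate]
Product: 15 4β-[4,6-bis(benzyloxy)-2-hydroxy-3-vinylphenyl]-5,7,3',4',5'-penta-O-benzylepigallocatechin 3-O-[3,4,5-tris(benzyloxy)benzoate]
Conditions: Ph3PCH3Br (3.2 equiv), KOtBu (3.0 equiv), THF, 0 °C to rt; chromatography on Et3N-washed silica, used at once
Reagents that add atoms: methyltriphenylphosphonium bromide (as its ylide), C[P+](c1ccccc1)(c1ccccc1)c1ccccc1.[Br-]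
Why: Wittig methylenation of a salicylaldehyde with excess ylide, the first equivalent being used up by the phenol, while the hindered gallate ester is inert to the ylide at this temperature.

Step 11
Reactants: 15 4β-[4,6-bis(benzyloxy)-2-hydroxy-3-vinylphenyl]-5,7,3',4',5'-penta-O-benzylepigallocatechin 3-O-[3,4,5-tris(benzyloxy)benzoate]; 5 tert-butyl (E)-3-[3,4,5-tris(benzyloxy)phenyl]allyl carbonate (1.3 equiv)
Product: 17 4β-{4,6-bis(benzyloxy)-2-[(S)-1-(3,4,5-tris(benzyloxy)phenyl)prop-2-enyloxy]-3-vinylphenyl}-5,7,3',4',5'-penta-O-benzylepigallocatechin 3-O-[3,4,5-tris(benzyloxy)benzoate], via lithium phenoxide 16 (not isolated)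
Conditions: LiHMDS (1.0 equiv), THF, 0 °C; then 5, [Ir(cod)Cl]2 (2.5 mol%), (Sa,Sc,Sc)-BINOL N,N-bis(1-phenylethyl)phosphoramidite (5 mol%, pre-activated with n-PrNH2), THF, rt to 35 °C
Reagents that add atoms: none
Why: iridium-catalysed asymmetric allylic etherification, in which the cyclometalated Ir–phosphoramidite ionises the carbonate to a π-allyl complex and the phenoxide attacks its aryl-bearing terminus to give the branched ether; the ligand selects the face and so sets the new (S) centre under catalyst control (the (Sa,Sc,Sc) ligand is expected to give this sense, and its antipode would be used if a model phenol shows the opposite).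

Step 12
Reactants: 17 4β-{4,6-bis(benzyloxy)-2-[(S)-1-(3,4,5-tris(benzyloxy)phenyl)prop-2-enyloxy]-3-vinylphenyl}-5,7,3',4',5'-penta-O-benzylepigallocatechin 3-O-[3,4,5-tris(benzyloxy)benzoate]
Product: 18 5,7,3',4',5'-penta-O-benzylepigallocatechin 3-O-[3,4,5-tris(benzyloxy)benzoate] linked 4β→8 to (2S)-5,7-bis(benzyloxy)-2-[3,4,5-tris(benzyloxy)phenyl]-2H-chromene
Conditions: Grubbs second-generation catalyst (5–10 mol%), 1,4-benzoquinone (20 mol%), CH2Cl2 (0.005 M), 40 °C, dark
Reagents that add atoms: none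
Why: Olefin metathesis by the Chauvin mechanism: the ruthenium benzylidene exchanges onto the unhindered terminal alkene of the allyl ether, the new alkylidene adds across the styrenyl C=C on C4a in a [2+2] step, and cycloreversion of the metallacyclobutane gives C3=C4 and a ruthenium methylidene that leaves as ethylene. The closest known reaction type is ring-closing metathesis of 2-vinylphenyl allyl ethers to 2H-chromenes. The pyran ring closes as a six-membered ring by intramolecular metathesis of two terminal alkenes, and the ring size enforces the cis alkene. No stereocentre forms; the (S) centre at C2 was set in step 11 and none of its bonds takes part. The step needs ring closure to win over alkene migration, which would turn the allyl ether into an enol ether and erase C2, and over ionisation of the doubly activated C2–O bond: benzoquinone scavenges ruthenium hydrides, the medium is neutral, high dilution suppresses cross-metathesis, and there are no other non-aromatic alkenes. Light is excluded because 2-aryl-2H-chromenes can open photochemically to quinone methides.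

Step 13
Reactants: 18 5,7,3',4',5'-penta-O-benzylepigallocatechin 3-O-[3,4,5-tris(benzyloxy)benzoate] linked 4β→8 to (2S)-5,7-bis(benzyloxy)-2-[3,4,5-tris(benzyloxy)phenyl]-2H-chromene
Product: 20 upper unit as in 18 linked 4β→8 to (2R,3S)-5,7-bis(benzyloxy)-2-[3,4,5-tris(benzyloxy)phenyl]chroman-3-ol (2,3-trans), via C3 alkylborane 19 (not isolated)
Conditions: BH3·THF (3 equiv), THF, 0 °C to rt; then NaBO3·4H2O, THF/H2O, rt
Reagents that add atoms: sodium perborate (oxygen at C3), [Na+].[O-]OB=O; borane as its THF complex (boron in 19 only), B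
Why: hydroboration–oxidation of a flav-3-ene, in which boron adds to C3 (positive charge builds at benzylic C4 next to the electron-rich A ring) syn with hydrogen on the face opposite the C2 aryl, and oxidation with retention gives the 2,3-trans alcohol; perborate is used so that the gallate ester is not cleaved.

Step 14
Reactants: 20 upper unit as in 18 linked 4β→8 to (2R,3S)-5,7-bis(benzyloxy)-2-[3,4,5-tris(benzyloxy)phenyl]chroman-3-ol
Product: 21 upper unit as in 18 linked 4β→8 to (2R)-5,7-bis(benzyloxy)-2-[3,4,5-tris(benzyloxy)phenyl]chroman-3-one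
Conditions: Dess–Martin periodinane, NaHCO3, wet CH2Cl2, 0 °C to rt; used directly
Reagents that add atoms: none
Why: Dess–Martin oxidation of the only free hydroxyl under buffered, base-free conditions, which keeps the enolisable C2 centre of the flavan-3-one intact.

Step 15
Reactants: 21 upper unit as in 18 linked 4β→8 to (2R)-5,7-bis(benzyloxy)-2-[3,4,5-tris(benzyloxy)phenyl]chroman-3-one
Product: 22 upper unit as in 18 linked 4β→8 to (2R,3R)-5,7-bis(benzyloxy)-2-[3,4,5-tris(benzyloxy)phenyl]chroman-3-ol (2,3-cis)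
Conditions: L-Selectride (1.5 equiv), LiBr, THF, −78 °C; aqueous quench
Reagents that add atoms: none
Why: hindered-hydride ketone reduction in which L-Selectride attacks the flavan-3-one from the face away from the C2 aryl to give the axial, 2,3-cis alcohol, as known for benzylated flavan-3-ones, while the ester is untouched at −78 °C.

Step 16
Reactants: 22 upper unit as in 18 linked 4β→8 to (2R,3R)-5,7-bis(benzyloxy)-2-[3,4,5-tris(benzyloxy)phenyl]chroman-3-ol; 9 3,4,5-tris(benzyloxy)benzoic acid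
Product: 23 hexadeca-O-benzylrhodisin
Conditions: DCC, DMAP, CH2Cl2, rt
Reagents that add atoms: none
Why: Steglich esterification of the single remaining hydroxyl, the same acylation that is routine for the axial 3-hydroxyl of benzylated epicatechin-type flavanols.

Step 17
Reactants: 23 hexadeca-O-benzylrhodisin
Product: 24 rhodisin
Conditions: H2 (1 atm), Pd(OH)2/C, THF/MeOH/H2O, rt; filtration and lyophilisation under argon
Reagents that add atoms: none
Why: catalytic hydrogenolysis of the sixteen benzyl ethers under neutral conditions, which the gallate esters and the interflavan C4–C8 bond survive.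

**Compound list**

1 | 3,4,5-trihydroxybenzaldehyde | O=Cc1cc(O)c(O)c(O)c1 | starting material
2 | 3,4,5-tris(benzyloxy)benzaldehyde | O=Cc1cc(OCc2ccccc2)c(OCc2ccccc2)c(OCc2ccccc2)c1 | intermediate
3 | ethyl (E)-3-[3,4,5-tris(benzyloxy)phenyl]prop-2-enoate | CCOC(=O)/C=C/c1cc(OCc2ccccc2)c(OCc2ccccc2)c(OCc2ccccc2)c1 | intermediate
4 | (E)-3-[3,4,5-tris(benzyloxy)phenyl]prop-2-en-1-ol | OC/C=C/c1cc(OCc2ccccc2)c(OCc2ccccc2)c(OCc2ccccc2)c1 | intermediate
5 | tert-butyl (E)-3-[3,4,5-tris(benzyloxy)phenyl]allyl carbonate | CC(C)(C)OC(=O)OC/C=C/c1cc(OCc2ccccc2)c(OCc2ccccc2)c(OCc2ccccc2)c1 | intermediate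
6 | (−)-epigallocatechin, (2R,3R) | O[C@@H]1Cc2c(O)cc(O)cc2O[C@@H]1c1cc(O)c(O)c(O)c1 | starting material
7 | 5,7,3',4',5'-penta-O-benzyl-(−)-epigallocatechin | O[C@@H]1Cc2c(OCc3ccccc3)cc(OCc3ccccc3)cc2O[C@@H]1c1cc(OCc2ccccc2)c(OCc2ccccc2)c(OCc2ccccc2)c1 | intermediate
8 | 4β-(2-ethoxyethoxy)-5,7,3',4',5'-penta-O-benzylepigallocatechin (2,3-cis, 3,4-trans) | O[C@@H]1[C@@H](OCCOCC)c2c(OCc3ccccc3)cc(OCc3ccccc3)cc2O[C@@H]1c1cc(OCc2ccccc2)c(OCc2ccccc2)c(OCc2ccccc2)c1 | intermediate
9 | 3,4,5-tris(benzyloxy)benzoic acid | OC(=O)c1cc(OCc2ccccc2)c(OCc2ccccc2)c(OCc2ccccc2)c1 | starting material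
10 | 4β-(2-ethoxyethoxy)-5,7,3',4',5'-penta-O-benzylepigallocatechin 3-O-[3,4,5-tris(benzyloxy)benzoate] | O=C(O[C@@H]1[C@@H](OCCOCC)c2c(OCc3ccccc3)cc(OCc3ccccc3)cc2O[C@@H]1c1cc(OCc2ccccc2)c(OCc2ccccc2)c(OCc2ccccc2)c1)c1cc(OCc2ccccc2)c(OCc2ccccc2)c(OCc2ccccc2)c1 | intermediate
11 | 3,5-bis(benzyloxy)phenol | Oc1cc(OCc2ccccc2)cc(OCc2ccccc2)c1 | starting material
12 | 4β-[4,6-bis(benzyloxy)-2-hydroxyphenyl]-5,7,3',4',5'-penta-O-benzylepigallocatechin 3-O-[3,4,5-tris(benzyloxy)benzoate] | O=C(O[C@@H]1[C@@H](c2c(OCc3ccccc3)cc(OCc3ccccc3)cc2O)c2c(OCc3ccccc3)cc(OCc3ccccc3)cc2O[C@@H]1c1cc(OCc2ccccc2)c(OCc2ccccc2)c(OCc2ccccc2)c1)c1cc(OCc2ccccc2)c(OCc2ccccc2)c(OCc2ccccc2)c1 | intermediate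
13 | 4β-[4,6-bis(benzyloxy)-2-hydroxy-3-(hydroxymethyl)phenyl] analogue of 12 (salicyl alcohol, formed as its magnesium salt) | O=C(O[C@@H]1[C@@H](c2c(OCc3ccccc3)cc(OCc3ccccc3)c(CO)c2O)c2c(OCc3ccccc3)cc(OCc3ccccc3)cc2O[C@@H]1c1cc(OCc2ccccc2)c(OCc2ccccc2)c(OCc2ccccc2)c1)c1cc(OCc2ccccc2)c(OCc2ccccc2)c(OCc2ccccc2)c1 | intermediate (not isolated)
14 | 4β-[4,6-bis(benzyloxy)-3-formyl-2-hydroxyphenyl] analogue of 12 | O=C(O[C@@H]1[C@@H](c2c(OCc3ccccc3)cc(OCc3ccccc3)c(C=O)c2O)c2c(OCc3ccccc3)cc(OCc3ccccc3)cc2O[C@@H]1c1cc(OCc2ccccc2)c(OCc2ccccc2)c(OCc2ccccc2)c1)c1cc(OCc2ccccc2)c(OCc2ccccc2)c(OCc2ccccc2)c1 | intermediate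
15 | 4β-[4,6-bis(benzyloxy)-2-hydroxy-3-vinylphenyl] analogue of 12 | O=C(O[C@@H]1[C@@H](c2c(OCc3ccccc3)cc(OCc3ccccc3)c(C=C)c2O)c2c(OCc3ccccc3)cc(OCc3ccccc3)cc2O[C@@H]1c1cc(OCc2ccccc2)c(OCc2ccccc2)c(OCc2ccccc2)c1)c1cc(OCc2ccccc2)c(OCc2ccccc2)c(OCc2ccccc2)c1 | intermediate
16 | lithium phenoxide of 15 | O=C(O[C@@H]1[C@@H](c2c(OCc3ccccc3)cc(OCc3ccccc3)c(C=C)c2[O-])c2c(OCc3ccccc3)cc(OCc3ccccc3)cc2O[C@@H]1c1cc(OCc2ccccc2)c(OCc2ccccc2)c(OCc2ccccc2)c1)c1cc(OCc2ccccc2)c(OCc2ccccc2)c(OCc2ccccc2)c1.[Li+] | intermediate (not isolated)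
17 | 4β-{4,6-bis(benzyloxy)-2-[(S)-1-(3,4,5-tris(benzyloxy)phenyl)prop-2-enyloxy]-3-vinylphenyl}-5,7,3',4',5'-penta-O-benzylepigallocatechin 3-O-[3,4,5-tris(benzyloxy)benzoate] (metathesis precursor) | O=C(O[C@@H]1[C@@H](c2c(OCc3ccccc3)cc(OCc3ccccc3)c(C=C)c2O[C@H](c2cc(OCc3ccccc3)c(OCc3ccccc3)c(OCc3ccccc3)c2)C=C)c2c(OCc3ccccc3)cc(OCc3ccccc3)cc2O[C@@H]1c1cc(OCc2ccccc2)c(OCc2ccccc2)c(OCc2ccccc2)c1)c1cc(OCc2ccccc2)c(OCc2ccccc2)c(OCc2ccccc2)c1 | intermediate
18 | protected upper epigallocatechin gallate linked 4β→8 to (2S)-5,7-bis(benzyloxy)-2-[3,4,5-tris(benzyloxy)phenyl]-2H-chromene | O=C(O[C@@H]1[C@@H](c2c(OCc3ccccc3)cc(OCc3ccccc3)c3c2O[C@H](c2cc(OCc4ccccc4)c(OCc4ccccc4)c(OCc4ccccc4)c2)C=C3)c2c(OCc3ccccc3)cc(OCc3ccccc3)cc2O[C@@H]1c1cc(OCc2ccccc2)c(OCc2ccccc2)c(OCc2ccccc2)c1)c1cc(OCc2ccccc2)c(OCc2ccccc2)c(OCc2ccccc2)c1 | intermediate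
19 | lower-unit C3 alkylborane (boron trans to the C2 aryl) | O=C(O[C@@H]1[C@@H](c2c(OCc3ccccc3)cc(OCc3ccccc3)c3c2O[C@H](c2cc(OCc4ccccc4)c(OCc4ccccc4)c(OCc4ccccc4)c2)[C@@H](B)C3)c2c(OCc3ccccc3)cc(OCc3ccccc3)cc2O[C@@H]1c1cc(OCc2ccccc2)c(OCc2ccccc2)c(OCc2ccccc2)c1)c1cc(OCc2ccccc2)c(OCc2ccccc2)c(OCc2ccccc2)c1 | intermediate (not isolated)
20 | protected dimer with lower (2R,3S)-2,3-trans-flavan-3-ol | O=C(O[C@@H]1[C@@H](c2c(OCc3ccccc3)cc(OCc3ccccc3)c3c2O[C@H](c2cc(OCc4ccccc4)c(OCc4ccccc4)c(OCc4ccccc4)c2)[C@@H](O)C3)c2c(OCc3ccccc3)cc(OCc3ccccc3)cc2O[C@@H]1c1cc(OCc2ccccc2)c(OCc2ccccc2)c(OCc2ccccc2)c1)c1cc(OCc2ccccc2)c(OCc2ccccc2)c(OCc2ccccc2)c1 | intermediate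
21 | protected dimer with lower (2R)-flavan-3-one | O=C(O[C@@H]1[C@@H](c2c(OCc3ccccc3)cc(OCc3ccccc3)c3c2O[C@H](c2cc(OCc4ccccc4)c(OCc4ccccc4)c(OCc4ccccc4)c2)C(=O)C3)c2c(OCc3ccccc3)cc(OCc3ccccc3)cc2O[C@@H]1c1cc(OCc2ccccc2)c(OCc2ccccc2)c(OCc2ccccc2)c1)c1cc(OCc2ccccc2)c(OCc2ccccc2)c(OCc2ccccc2)c1 | intermediate
22 | protected dimer with lower (2R,3R)-2,3-cis-flavan-3-ol | O=C(O[C@@H]1[C@@H](c2c(OCc3ccccc3)cc(OCc3ccccc3)c3c2O[C@H](c2cc(OCc4ccccc4)c(OCc4ccccc4)c(OCc4ccccc4)c2)[C@H](O)C3)c2c(OCc3ccccc3)cc(OCc3ccccc3)cc2O[C@@H]1c1cc(OCc2ccccc2)c(OCc2ccccc2)c(OCc2ccccc2)c1)c1cc(OCc2ccccc2)c(OCc2ccccc2)c(OCc2ccccc2)c1 | intermediate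
23 | hexadeca-O-benzylrhodisin | O=C(O[C@@H]1[C@@H](c2c(OCc3ccccc3)cc(OCc3ccccc3)c3c2O[C@H](c2cc(OCc4ccccc4)c(OCc4ccccc4)c(OCc4ccccc4)c2)[C@H](OC(=O)c2cc(OCc4ccccc4)c(OCc4ccccc4)c(OCc4ccccc4)c2)C3)c2c(OCc3ccccc3)cc(OCc3ccccc3)cc2O[C@@H]1c1cc(OCc2ccccc2)c(OCc2ccccc2)c(OCc2ccccc2)c1)c1cc(OCc2ccccc2)c(OCc2ccccc2)c(OCc2ccccc2)c1 | intermediate
24 | rhodisin | O=C(O[C@@H]1[C@@H](c2c(O)cc(O)c3c2O[C@H](c2cc(O)c(O)c(O)c2)[C@H](OC(=O)c2cc(O)c(O)c(O)c2)C3)c2c(O)cc(O)cc2O[C@@H]1c1cc(O)c(O)c(O)c1)c1cc(O)c(O)c(O)c1 | target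

**Count**

Total steps: 17. Longest linear sequence: 13 steps (6 to 24, steps 5–17).

**Steps most likely to fail**

Step 11. The lithium phenoxide is flanked by two ortho substituents and may attack the allyliridium intermediate too slowly, so that carbonate decomposition, formation of the linear ether or loss of facial control take over. The fallback sets out from 15 and comes back at 17. Aldehyde 2 would be treated with ethynylmagnesium bromide (THF, 0 °C) to give racemic 1-[3,4,5-tris(benzyloxy)phenyl]prop-2-yn-1-ol F1. Mitsunobu etherification of phenol 15 with F1 (PPh3, DIAD, toluene, 0 °C to rt, sonication if slow) would give the aryl propargyl ether F2 as a pair of epimers at the ether carbon, to be separated by chromatography. Lindlar semi-hydrogenation of the (S) epimer (H2, Pd/CaCO3–Pb, quinoline, EtOAc) would then give 17. The C–O bond is here made by displacement at a propargylic carbinol instead of through a metal allyl, at the price of catalyst control.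

Step 8. The C4 cation may alkylate the phenol at the carbon between its two benzyloxy groups, or twice, which would give regioisomers and oligomers. The fallback sets out from 10 and comes back at 12. Compound 10 would be condensed with excess phloroglucinol, in which all three ring carbons are equivalent (BF3·OEt2, THF/CH2Cl2, −40 °C), to give the 4β-(2,4,6-trihydroxyphenyl) adduct F3. Benzylation with two equivalents of benzyl bromide (K2CO3, DMF, 0 °C) would then take the unhindered para hydroxyl first and one of the two equivalent ortho hydroxyls second, which is 12.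

Step 12. Ring closure at the styrene between two ortho oxygens may be slow enough for ruthenium hydrides to migrate the allyl ether alkene, which would destroy C2 and divert material to ring-contracted or cleaved products. The fallback sets out from 12 and comes back at 18. Phenol 12, which still has one free ortho carbon, would be etherified with F1 under Mitsunobu conditions to the aryl propargyl ether F4 (epimers separated). A cationic gold(I) catalyst (Ph3PAuNTf2, CH2Cl2, rt) would then close the ring by 6-endo-dig hydroarylation of the alkyne by that ortho carbon, a known route from aryl propargyl ethers to 2H-chromenes, and give 18 with the ether stereocentre untouched.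

**Further compounds**

F1 | step 11 | racemic 1-[3,4,5-tris(benzyloxy)phenyl]prop-2-yn-1-ol | C#CC(O)c1cc(OCc2ccccc2)c(OCc2ccccc2)c(OCc2ccccc2)c1
F2 | step 11 | 4β-{4,6-bis(benzyloxy)-2-[(S)-1-(3,4,5-tris(benzyloxy)phenyl)prop-2-ynyloxy]-3-vinylphenyl} analogue of 12 (wanted epimer) | O=C(O[C@@H]1[C@@H](c2c(OCc3ccccc3)cc(OCc3ccccc3)c(C=C)c2O[C@H](c2cc(OCc3ccccc3)c(OCc3ccccc3)c(OCc3ccccc3)c2)C#C)c2c(OCc3ccccc3)cc(OCc3ccccc3)cc2O[C@@H]1c1cc(OCc2ccccc2)c(OCc2ccccc2)c(OCc2ccccc2)c1)c1cc(OCc2ccccc2)c(OCc2ccccc2)c(OCc2ccccc2)c1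
F3 | step 8 | 4β-(2,4,6-trihydroxyphenyl)-5,7,3',4',5'-penta-O-benzylepigallocatechin 3-O-[3,4,5-tris(benzyloxy)benzoate] | O=C(O[C@@H]1[C@@H](c2c(O)cc(O)cc2O)c2c(OCc3ccccc3)cc(OCc3ccccc3)cc2O[C@@H]1c1cc(OCc2ccccc2)c(OCc2ccccc2)c(OCc2ccccc2)c1)c1cc(OCc2ccccc2)c(OCc2ccccc2)c(OCc2ccccc2)c1
F4 | step 12 | 4β-{4,6-bis(benzyloxy)-2-[(S)-1-(3,4,5-tris(benzyloxy)phenyl)prop-2-ynyloxy]phenyl} analogue of 12 (wanted epimer) | O=C(O[C@@H]1[C@@H](c2c(OCc3ccccc3)cc(OCc3ccccc3)cc2O[C@H](c2cc(OCc3ccccc3)c(OCc3ccccc3)c(OCc3ccccc3)c2)C#C)c2c(OCc3ccccc3)cc(OCc3ccccc3)cc2O[C@@H]1c1cc(OCc2ccccc2)c(OCc2ccccc2)c(OCc2ccccc2)c1)c1cc(OCc2ccccc2)c(OCc2ccccc2)c(OCc2ccccc2)c1
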